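## The problem

The target, CNP0246965.4, is a spiro[4.5]decane: a cyclopentane (ring A, C1–C4) and a cyclohexane (ring B, C6–C10) share the quaternary carbon C5, which stands between two carbinol carbons, secondary C1 and tertiary C10 (methyl, hydroxyl). Five stereocentres (1R,2S,5S,6R,10S) surround C5: the C10 oxygen is cis to C1 on ring B, the C6 hydroxypropyl chain lies on the same face of ring B as that oxygen, and the C1 hydroxyl and the C2 side chain are cis on the face of ring A turned towards C6. Two stereodefined alkenes complete the task: the tetrasubstituted (E)-enal exocyclic to C7, and the E-trisubstituted alkene that opens the C2 side chain and continues as an (E)-diene ending in a 1,1-disubstituted unit. Stereocontrol can be relayed: an oxygen at C7 (a ketone in the end) can steer an oxidant to one face of a C5=C10 alkene, the C10 hydroxyl can then deliver hydride to a C1 ketone, and the C1 hydroxyl can tie a C2 acetic acid arm into a cis-fused lactone that also dictates the side-chain alkene geometry. Three things will not survive rough treatment: the enal (E/Z-labile, with C6 as its epimerisable γ-position), the conjugated triene with its allylic alcohol (acid, oxidants, boranes), and any intermediate in which the C10 hydroxyl is β to a C1 ketone (retro-aldol). The enabling feature is the triad C1–O / quaternary C5 / C10(Me)–O: this is what a 1,2-shift in a 2,3-epoxy alcohol leaves behind, and if C1–C4 are redrawn as a cyclobutanol on C5 of a C5–C10 epoxide, ring A arises by ring expansion.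

## Retrosynthesis

**Unmasking and the side chain.** Target 35 is taken back to its dimethyl acetal 34, so that the last step only frees the enal. In 34 the C1 hydroxyl and the allylic CH2OH are the two ends of a γ-lactone, which leads to triene lactone 33. The C=C bond between the lactone α-carbon and the dienyl chain is then cut (aldol condensation) to lactone 25 and dienal 30. Cutting the diene single bond instead would need a stereodefined trisubstituted alkenyl halide on ring A, and cutting C2–C(sp2) would need α-alkenylation of a hindered ketone. The lactone cut removes ten carbons and the whole triene; it makes the C1/C2 cis relation a ring constraint and the E-alkene the thermodynamic outcome. The forward steps need an amide base and an aluminium hydride, which is why the enal must already be present in masked form.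

**The ring B enal.** Acetal 25 comes from enal 24, and the tetrasubstituted C7=C bond is cut to ketone 22 and an isopropenyl nucleophile (tertiary allylic alcohol 23, then Babler–Dauben oxidative transposition). Olefination of this α-branched, hindered ketone with a stabilised phosphorus reagent is the neighbouring option and is expected to be sluggish. A small organocerium reagent followed by an intramolecular [3,3] shift is asked to do less. The step is placed before the triene exists, so the chromium oxidant never meets it and the E/Z isomers can be sorted on a robust intermediate.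

**The lactone.** Keto lactone 22 comes from hydroxy lactone 21, and this from keto ester 19. The C2–CH2 bond is cut back to spiro ketol 18 and methyl bromoacetate, and the C1–H bond is assigned to a hydride delivered by the C10 hydroxyl. The neighbouring option, building the arm from the C1 oxygen after reduction by radical cyclisation, fixes C2 with certainty but costs three more steps; it is kept as a fallback. The forward steps need C2 alkylation on the ring A face next to C6 and a reduction that the C10 hydroxyl alone directs.

**The key disconnection.** In 18 the C4–C5 bond is cut and C4 is reattached to C1. This gives bis-silyl epoxide 17, a 1-(epoxycyclohexyl)cyclobutanol silyl ether. Alkylating C5 between two oxygenated carbons, or closing ring B by an aldol reaction, would have to build the quaternary centre and the tertiary carbinol in separate events. The 1,2-shift makes C5 and C10 from one epoxide, stereospecifically. The precursor is much simpler: the spiro centre becomes a tetrasubstituted alkene and two stereocentres reduce to one choice of alkene face. The forward reaction must break C5–O and not C10–O, and must migrate with inversion.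

**The epoxide and the absolute configuration.** Epoxide 17 comes from epoxy alcohol 16 and this from homoallylic alcohol 15. The oxygen has to enter on the face that carries the C6 chain, against the steric bias, so it is delivered by the cis C7 hydroxyl (C1 of the cyclohexene). The cyclobutanol is kept silylated because a free allylic hydroxyl would deliver the oxidant to the other face. Pivalate 15 comes from diol 14, and this from acetate 12 by hydroboration of the allyl group. Acetate 12 comes from racemic cis-alcohol 11 by lipase resolution, and 11 from β,γ-unsaturated ketone 10. An asymmetric reduction of 10 with dynamic resolution was weighed and set aside: its base would move the alkene into conjugation, and a dialkyl ketone of this kind is a poor substrate for the usual transfer-hydrogenation catalysts.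

**The cyclohexene.** Ketone 10 comes from dienol ether 9, in which the C5–cyclobutane bond is cut to alkenylstannane 5 (as its lithium reagent 7) and cyclobutanone 6. Stannane 5 comes from dienyl triflate 4, methylated vinylogous ester 3, vinylogous ester 2 and dione 1. The vinylogous ester has a single α′ position, so the methyl group and the tetrasubstituted alkene are placed without regiochemical doubt. A dehydration or an olefination at C5=C10 would not give that certainty. The enol ether also masks the C7 carbonyl during the organolithium step.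

**The dienal.** Dienal 30 is cut at its C3–C4 bond (sp2–sp2 coupling) to enol triflate 27 and boronate 28. Triflate 27 comes from ketone 26, which supplies eight of the ten carbons; the kinetic enolate fixes the 1,1-disubstituted alkene.

## Roads not taken

**Alternative 1:** ring B would be closed last at C5–C6. The forward key step deprotonates the open-chain precursor of A1 twice and oxidises the bis-enolate with Fe(acac)3, which joins a cyclopentenone α-carbon to a ketone α-carbon and gives spiro dienedione A1.
- Merits: one C–C bond creates the quaternary C5 and the C6 stereocentre with its chain. Both ring carbonyls arrive at the right oxidation level, and the C7 ketone sits where the enal needs it, so no sacrificial C7 carbinol is required.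
- Weak points: an oxidative hetero-coupling has to form a quaternary carbon next to a tertiary ether. Homo-coupling, over-oxidation and isomerisation of the Z-enone compete. The configurations at C5 and C6 depend on a single remote centre (C10) through a flexible closure. Two enone alkenes must later be saturated selectively, and the C10 carbinol needs its own asymmetric construction.
- Comparison: A1 is reached in fewer steps and is better on ring B oxidation states than the chosen plan, which spends three steps on the C7 carbinol. The chosen plan sets against this a known, stereospecific 1,2-shift in which C5 and C10 come from one epoxide face.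

**Alternative 2:** ring B would be closed by forming C6–C7 together with a cyclobutane bond. The forward key step irradiates the dioxinone precursor of A2, whose C5 carries a vinyl group, to give photoadduct A2 by intramolecular [2+2] cycloaddition. A retro-aldol (de Mayo) fragmentation then opens the cyclobutane to the C7 ketone and a C6 propanoic acid chain.
- Merits: ring B, the C6 stereocentre, the three-carbon chain and the C7 ketone come from two operations. No hydroboration and no sacrificial stereocentre are needed.
- Weak points: the quaternary C5, the C1 silyl ether and the C10 tertiary ether must all be in place before the key step, so the hardest stereochemical problem is moved upstream and left unsolved. With a four-atom tether, straight versus crossed closure and facial selectivity are hard to predict. The step is a photoreaction on a fully substituted enone, and a tertiary methoxymethyl ether must be removed late.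
- Comparison: in functional-group economy on ring B this road is better than the chosen one. The chosen plan is stronger at C5/C10, uses only thermal steps, and reaches spiro ketol 18 in thirteen steps, which the unsolved precursor of A2 is unlikely to match.

**Alternative 3:** ring A would be closed last at C1–C2. The forward key step is tin–lithium exchange in the eight-membered allylic α-stannyl ether that precedes A3, followed by a transannular [2,3]-Wittig shift. This contracts the ring to cyclopentanol A3 and creates the trisubstituted side-chain alkene.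
- Merits: the C1 hydroxyl, the cis C2 substituent and the alkene geometry are set by one concerted, mechanism-controlled step. This is better than the enolate face selectivity and the thermodynamic elimination on which the chosen plan relies.
- Weak points: a medium ring must be closed at a neopentyl position beside the spiro centre, with a configurationally defined α-alkoxystannane. The [1,2]-shift competes. Five protecting groups of four kinds are carried, and the product still needs its CH2O terminus turned into the diene and its ketal into the enal.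
- Comparison: the chosen plan cannot match the intrinsic control at C2. It sets against it a cis-lactone that enforces the same two relationships in five ordinary steps with two protecting groups.

Key step: step 13

Remarks on the chemistry:
- Locants C1–C10 are those of spiro[4.5]decane (C5 spiro, C1–C4 ring A, C6–C10 ring B); in the text they are also used for the corresponding atoms of the cyclohexene precursors, whose own names use cyclohexene or oxabicycloheptane numbering.
- Compounds 3 and 10 are racemic; racemic 11 is drawn as its (1R,2S) enantiomer.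
- The lipase in step 8 is assumed to acylate the 1R carbinol, as the usual preference for secondary alcohols (larger substituent on the C2 side) predicts.
- Compound 23 is carried as a mixture of C7 epimers; this centre is erased in step 18.

## Steps

Step 1
Reactants: 1 2-allylcyclohexane-1,3-dione
Product: 2 2-allyl-3-(2-methylpropoxy)cyclohex-2-en-1-one
Conditions: i-BuOH, p-TsOH (cat.), toluene, reflux, Dean–Stark
Reagents that add atoms: 2-methylpropan-1-ol, CC(C)CO
Why: Acid-catalysed enol etherification of a cyclic 1,3-dione (vinylogous ester formation); the dione is symmetric, so only one enol ether can form.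

Step 2
Reactants: 2 2-allyl-3-(2-methylpropoxy)cyclohex-2-en-1-one
Product: 3 rac-2-allyl-6-methyl-3-(2-methylpropoxy)cyclohex-2-en-1-one
Conditions: LiN(i-Pr)2, THF, −78 °C; MeI, −78 → 0 °C
Reagents that add atoms: iodomethane, CI
Why: Kinetic α′-deprotonation and alkylation of a vinylogous ester (Stork–Danheiser alkylation) places the future C10 methyl group; the new centre is racemic and becomes sp2 in step 3.

Step 3
Reactants: 3 rac-2-allyl-6-methyl-3-(2-methylpropoxy)cyclohex-2-en-1-one
Product: 4 6-allyl-2-methyl-5-(2-methylpropoxy)cyclohexa-1,5-dien-1-yl trifluoromethanesulfonate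
Conditions: LiN(i-Pr)2, THF, −78 °C; PhNTf2, −78 → 0 °C
Reagents that add atoms: N-phenylbis(trifluoromethanesulfonimide), O=S(=O)(N(c1ccccc1)S(=O)(=O)C(F)(F)F)C(F)(F)F
Why: The only α′ hydrogen is removed and the cross-conjugated enolate is O-sulfonylated (enol triflate formation), which fixes the future C5=C10 alkene.

Step 4
Reactants: 4 6-allyl-2-methyl-5-(2-methylpropoxy)cyclohexa-1,5-dien-1-yl trifluoromethanesulfonate
Product: 5 [6-allyl-2-methyl-5-(2-methylpropoxy)cyclohexa-1,5-dien-1-yl]trimethylstannane
Conditions: Me3SnSnMe3, Pd(PPh3)4 (cat.), LiCl, THF, 65 °C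
Reagents that add atoms: hexamethylditin, C[Sn](C)(C)[Sn](C)(C)C
Why: Palladium-catalysed stannylation of an alkenyl triflate with a distannane (Stille-type coupling) exchanges the triflate for tin without moving the alkene.

Step 5
Reactants: 5 [6-allyl-2-methyl-5-(2-methylpropoxy)cyclohexa-1,5-dien-1-yl]trimethylstannane; 6 cyclobutanone
Product: 9 {1-[6-allyl-2-methyl-5-(2-methylpropoxy)cyclohexa-1,5-dien-1-yl]cyclobutoxy}triethylsilane, via alkenyllithium 7 (not isolated), via lithium cyclobutoxide 8 (not isolated)
Conditions: MeLi, THF, −78 °C; 6, −78 °C; Et3SiCl, −78 °C → rt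
Reagents that add atoms: chlorotriethylsilane, CC[Si](Cl)(CC)CC
Why: Tin–lithium exchange gives the alkenyllithium, which adds 1,2 to the strained ketone; silylation of the alkoxide in the same flask masks the tertiary allylic carbinol, which would otherwise ionise in step 6 and compete as a directing group in step 11.

Step 6
Reactants: 9 {1-[6-allyl-2-methyl-5-(2-methylpropoxy)cyclohexa-1,5-dien-1-yl]cyclobutoxy}triethylsilane
Product: 10 rac-2-allyl-4-methyl-3-[1-(triethylsilyloxy)cyclobutyl]cyclohex-3-en-1-one
Conditions: oxalic acid, THF/H2O, 0 °C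
Reagents that add atoms: water, O
Why: Kinetic α-protonation and hydrolysis of the dienol ether gives the β,γ-unsaturated ketone, as in the mild hydrolysis of Birch-type dienol ethers; short exposure to a weak acid should avoid conjugation of the alkene and loss of the allylic silyl ether.

Step 7
Reactants: 10 rac-2-allyl-4-methyl-3-[1-(triethylsilyloxy)cyclobutyl]cyclohex-3-en-1-one
Product: 11 rac-(1R,2S)-2-allyl-4-methyl-3-[1-(triethylsilyloxy)cyclobutyl]cyclohex-3-en-1-ol (cis racemate)
Conditions: LiBH(s-Bu)3, THF, −78 °C; then H2O
Reagents that add atoms: none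
Why: Substrate-controlled ketone reduction: in either half-chair the bulky hydride should enter anti to the neighbouring allyl group and give the cis alcohol, and at −78 °C reduction should outrun enolisation of the acidic C2 hydrogen.

Step 8
Reactants: 11 rac-(1R,2S)-2-allyl-4-methyl-3-[1-(triethylsilyloxy)cyclobutyl]cyclohex-3-en-1-ol (cis racemate)
Product: 12 (1R,2S)-2-allyl-4-methyl-3-[1-(triethylsilyloxy)cyclobutyl]cyclohex-3-en-1-yl acetate
Conditions: immobilised Candida antarctica lipase B, vinyl acetate, t-BuOMe, 35 °C
Reagents that add atoms: vinyl acetate, C=COC(C)=O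
Why: Lipase-catalysed kinetic resolution by irreversible acyl transfer; the 1R alcohol should be acetylated and the (1S,2R) enantiomer left behind and separated, which fixes the absolute configuration of the route.

Step 9
Reactants: 12 (1R,2S)-2-allyl-4-methyl-3-[1-(triethylsilyloxy)cyclobutyl]cyclohex-3-en-1-yl acetate
Product: 14 (1R,2S)-2-(3-hydroxypropyl)-4-methyl-3-[1-(triethylsilyloxy)cyclobutyl]cyclohex-3-en-1-ol, via alkylborane 13 (not isolated)
Conditions: 9-BBN-H, THF, 0 °C → rt; then NaOH, H2O2, EtOH/H2O, 0 → 50 °C
Reagents that add atoms: hydrogen peroxide, OO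
Why: Anti-Markovnikov hydroboration of the terminal alkene (the tetrasubstituted alkene does not react with this borane); the alkaline peroxide oxidises the C–B bond and its hydroxide saponifies the acetate in the same operation.

Step 10
Reactants: 14 (1R,2S)-2-(3-hydroxypropyl)-4-methyl-3-[1-(triethylsilyloxy)cyclobutyl]cyclohex-3-en-1-ol
Product: 15 (1R,2S)-4-methyl-2-[3-(pivaloyloxy)propyl]-3-[1-(triethylsilyloxy)cyclobutyl]cyclohex-3-en-1-ol
Conditions: t-BuCOCl, pyridine, CH2Cl2, −20 → 0 °C
Reagents that add atoms: pivaloyl chloride, CC(C)(C)C(Cl)=O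
Why: Selective acylation of the primary over the hindered secondary alcohol; the non-enolisable pivalate should tolerate the amide bases of steps 14 and 22 and is removed by the hydride of step 24.

Step 11
Reactants: 15 (1R,2S)-4-methyl-2-[3-(pivaloyloxy)propyl]-3-[1-(triethylsilyloxy)cyclobutyl]cyclohex-3-en-1-ol
Product: 16 (1R,2R,3R,6S)-6-methyl-2-[3-(pivaloyloxy)propyl]-1-[1-(triethylsilyloxy)cyclobutyl]-7-oxabicyclo[4.1.0]heptan-3-ol
Conditions: VO(acac)2 (cat.), t-BuOOH, CH2Cl2, 0 °C → rt
Reagents that add atoms: tert-butyl hydroperoxide, CC(C)(C)OO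
Why: Hydroxyl-directed epoxidation of a homoallylic alcohol: the secondary hydroxyl, the only free one, binds the metal and delivers the peroxide oxygen to its own face of the alkene, which is also the face of the cis side chain; this one delivery sets both epoxide carbons (future C5 and C10).

Step 12
Reactants: 16 (1R,2R,3R,6S)-6-methyl-2-[3-(pivaloyloxy)propyl]-1-[1-(triethylsilyloxy)cyclobutyl]-7-oxabicyclo[4.1.0]heptan-3-ol
Product: 17 (1R,2R,3R,6S)-6-methyl-2-[3-(pivaloyloxy)propyl]-3-(triethylsilyloxy)-1-[1-(triethylsilyloxy)cyclobutyl]-7-oxabicyclo[4.1.0]heptane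
Conditions: Et3SiCl, imidazole, DMAP (cat.), DMF, rt
Reagents that add atoms: chlorotriethylsilane, CC[Si](Cl)(CC)CC
Why: Silylation of the secondary alcohol; the ether keeps the C7 oxygen away from the Lewis acid of step 13 and from the borohydride of step 15, and it is removed by the acid of step 15.

Step 13
Reactants: 17 (1R,2R,3R,6S)-6-methyl-2-[3-(pivaloyloxy)propyl]-3-(triethylsilyloxy)-1-[1-(triethylsilyloxy)cyclobutyl]-7-oxabicyclo[4.1.0]heptane
Product: 18 (5R,6S,7R,10S)-10-hydroxy-10-methyl-6-[3-(pivaloyloxy)propyl]-7-(triethylsilyloxy)spiro[4.5]decan-1-one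
Conditions: BF3·OEt2, CH2Cl2, −78 °C; then aq. NaHCO3
Reagents that add atoms: none
Why: BF3 binds the epoxide oxygen, and as the C5–O bond lengthens the cyclobutane C–C bond anti-periplanar to it migrates from the silyloxy carbon to C5 (forming C4–C5), while the oxygen lone pair builds the C1 oxocarbenium ion, which loses Et3SiF to leave the C1 ketone. The closest known reaction type is the Lewis-acid-promoted 1,2-shift of 2,3-epoxy alcohol silyl ethers (Tsuchihashi–Suzuki semipinacol rearrangement), here in its cyclobutanol-to-cyclopentanone ring-expanding form. Ring A is thus closed by ring expansion through a 1,2-alkyl shift and not by a cyclisation, and the step is driven by release of both oxirane and cyclobutane strain. C5 is formed with inversion, because the migrating carbon enters anti to the departing oxygen, so the epoxide face chosen in step 11 decides its configuration and places C1 on the side of the C10 oxygen. C10 keeps its configuration because its C–O bond is never broken. The step needs C5–O and not C10–O cleavage and a concerted shift in place of a free cation; the strained, oxygen-substituted migrating bond gives anchimeric assistance that ionisation at C10 lacks, and −78 °C in a non-nucleophilic solvent disfavours open cations. The C7 silyl ether and the pivalate should be spectators.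

Step 14
Reactants: 18 (5R,6S,7R,10S)-10-hydroxy-10-methyl-6-[3-(pivaloyloxy)propyl]-7-(triethylsilyloxy)spiro[4.5]decan-1-one
Product: 19 methyl 2-[(2S,5R,6S,7R,10S)-10-hydroxy-10-methyl-1-oxo-6-[3-(pivaloyloxy)propyl]-7-(triethylsilyloxy)spiro[4.5]decan-2-yl]acetate
Conditions: LiN(i-Pr)2 (2.3 equiv), THF, −78 °C; BrCH2CO2Me, DMPU, −78 → −45 °C; AcOH, −78 °C
Reagents that add atoms: methyl bromoacetate, COC(=O)CBr
Why: Alkylation of the dianion (C10 alkoxide plus the enolate, which can only form towards C2); once the enolate exists the retro-aldol path of the β-alkoxide ketone is closed, and the electrophile should enter C2 on the ring A face flanked by the C6 methine and not on the face flanked by the fully substituted C10; C2 stays epimerisable.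

Step 15
Reactants: 19 methyl 2-[(2S,5R,6S,7R,10S)-10-hydroxy-10-methyl-1-oxo-6-[3-(pivaloyloxy)propyl]-7-(triethylsilyloxy)spiro[4.5]decan-2-yl]acetate
Product: 21 cis-fused γ-lactone between the C1 oxygen and the C2 acetic acid arm of (1R,2S,5S,6S,7R,10S)-7,10-dihydroxy-10-methyl-6-[3-(pivaloyloxy)propyl]spiro[4.5]decane, via hydroxy ester 20 (not isolated)
Conditions: Me4NBH(OAc)3, MeCN/AcOH, −25 °C; then p-TsOH·H2O, MeOH, rt
Reagents that add atoms: none
Why: Evans–Saksena reduction: the C10 hydroxyl, the only free one, exchanges onto boron and delivers hydride to C1 from the C10 side, giving the 1,3-anti diol with the C1 hydroxyl on the C6 side, cis to the C2 arm; acid then closes the γ-lactone (only the cis hydroxy ester can lactonise) and removes the C7 silyl ether.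

Step 16
Reactants: 21 cis-fused γ-lactone between the C1 oxygen and the C2 acetic acid arm of (1R,2S,5S,6S,7R,10S)-7,10-dihydroxy-10-methyl-6-[3-(pivaloyloxy)propyl]spiro[4.5]decane
Product: 22 cis-fused γ-lactone between the C1 oxygen and the C2 acetic acid arm of (1R,2S,5S,6S,10S)-10-hydroxy-10-methyl-7-oxo-6-[3-(pivaloyloxy)propyl]spiro[4.5]decane
Conditions: Dess–Martin periodinane, NaHCO3, CH2Cl2, rt
Reagents that add atoms: none
Why: Dess–Martin oxidation of the only secondary alcohol; the buffered, non-basic medium should leave the now α-positioned C6 centre untouched.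

Step 17
Reactants: 22 cis-fused γ-lactone between the C1 oxygen and the C2 acetic acid arm of (1R,2S,5S,6S,10S)-10-hydroxy-10-methyl-7-oxo-6-[3-(pivaloyloxy)propyl]spiro[4.5]decane
Product: 23 cis-fused γ-lactone between the C1 oxygen and the C2 acetic acid arm of (1R,2S,5S,6S,10S)-7,10-dihydroxy-10-methyl-6-[3-(pivaloyloxy)propyl]-7-(prop-1-en-2-yl)spiro[4.5]decane (C7 epimers)
Conditions: CH2=C(CH3)MgBr, CeCl3, THF, −78 °C
Reagents that add atoms: isopropenylmagnesium bromide, CC(=C)[Mg]Br
Why: Organocerium 1,2-addition: the weakly basic reagent should add to the hindered, enolisable ketone without epimerising C6 and faster than to the lactone or the pivalate; one equivalent is spent on the C10 hydroxyl.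

Step 18
Reactants: 23 cis-fused γ-lactone between the C1 oxygen and the C2 acetic acid arm of (1R,2S,5S,6S,10S)-7,10-dihydroxy-10-methyl-6-[3-(pivaloyloxy)propyl]-7-(prop-1-en-2-yl)spiro[4.5]decane (C7 epimers)
Product: 24 cis-fused γ-lactone between the C1 oxygen and the C2 acetic acid arm of (2E)-2-[(1R,2S,5S,6R,10S)-10-hydroxy-10-methyl-6-[3-(pivaloyloxy)propyl]spiro[4.5]decan-7-ylidene]propanal
Conditions: [C5H5NH][CrO3Cl] (pyridinium chlorochromate), NaOAc, 4 Å MS, CH2Cl2, rt
Reagents that add atoms: pyridinium chlorochromate, [O-][Cr](=O)(=O)Cl.c1cc[nH+]cc1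
Why: Babler–Dauben oxidative transposition: the chromate ester of the tertiary allylic alcohol undergoes a [3,3] shift to the primary allylic chromate, which is oxidised to the enal; the mechanism does not secure the alkene geometry, so the E isomer (formyl on the C8 side) is separated here and the Z isomer returned to the mixture by photochemical equilibration.

Step 19
Reactants: 24 cis-fused γ-lactone between the C1 oxygen and the C2 acetic acid arm of (2E)-2-[(1R,2S,5S,6R,10S)-10-hydroxy-10-methyl-6-[3-(pivaloyloxy)propyl]spiro[4.5]decan-7-ylidene]propanal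
Product: 25 dimethyl acetal of 24 (7-[(E)-1,1-dimethoxypropan-2-ylidene] lactone)
Conditions: HC(OMe)3, PPTS (cat.), MeOH, rt
Reagents that add atoms: trimethyl orthoformate, COC(OC)OC; methanol, CO
Why: Acid-catalysed acetalisation with an orthoformate as water scavenger masks the aldehyde against the amide base and the hydride of steps 22–24; the fully substituted β-carbon rules out conjugate addition of methanol.

Step 20
Reactants: 26 6-methylhept-5-en-2-one
Product: 27 6-methylhepta-1,5-dien-2-yl trifluoromethanesulfonate
Conditions: LiN(i-Pr)2, THF, −78 °C; PhNTf2, −78 → 0 °C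
Reagents that add atoms: N-phenylbis(trifluoromethanesulfonimide), O=S(=O)(N(c1ccccc1)S(=O)(=O)C(F)(F)F)C(F)(F)F
Why: Kinetic deprotonation of the methyl ketone on its methyl side and O-sulfonylation of the terminal enolate (enol triflate formation) fix the 1,1-disubstituted alkene.

Step 21
Reactants: 27 6-methylhepta-1,5-dien-2-yl trifluoromethanesulfonate; 28 2-[(1E)-3,3-diethoxyprop-1-en-1-yl]-4,4,5,5-tetramethyl-1,3,2-dioxaborolane
Product: 30 (2E)-8-methyl-4-methylidenenona-2,7-dienal, via diethyl acetal 29 (not isolated)
Conditions: Pd(PPh3)4 (cat.), K3PO4, dioxane/H2O, 60 °C; then 1 M HCl, THF, 0 °C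
Reagents that add atoms: water, O
Why: Suzuki–Miyaura coupling of an alkenyl triflate with an (E)-alkenylboronate proceeds with retention at both partners and gives the 2-substituted diene; dilute acid then frees the aldehyde, which is used fresh because it can dimerise by Diels–Alder reaction.

Step 22
Reactants: 25 dimethyl acetal of 24 (7-[(E)-1,1-dimethoxypropan-2-ylidene] lactone); 30 (2E)-8-methyl-4-methylidenenona-2,7-dienal
Product: 31 aldol adduct: lactone 25 carrying at its α-carbon a (2E)-1-hydroxy-8-methyl-4-methylidenenona-2,7-dien-1-yl group (mixture at the two new centres)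
Conditions: LiN(i-Pr)2 (2.2 equiv), THF, −78 °C; 30, −78 °C
Reagents that add atoms: none
Why: Aldol addition of the lactone lithium enolate (the second equivalent of base holds the C10 alkoxide) to the enal in the 1,2 sense at low temperature; the two new stereocentres disappear in step 23.

Step 23
Reactants: 31 aldol adduct: lactone 25 carrying at its α-carbon a (2E)-1-hydroxy-8-methyl-4-methylidenenona-2,7-dien-1-yl group (mixture at the two new centres)
Product: 33 triene lactone: lactone 25 carrying at its α-carbon an (E)-configured (2E)-8-methyl-4-methylidenenona-2,7-dien-1-ylidene group, via allylic mesylate 32 (not isolated)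
Conditions: MsCl, Et3N, CH2Cl2, −20 °C; then DBU, 0 °C → rt
Reagents that add atoms: none
Why: Mesylation of the secondary alcohol (the tertiary C10 hydroxyl does not react) and E1cB elimination give the α-alkylidene lactone; the thermodynamically preferred E isomer, with the dienyl chain anti to the lactone carbonyl, is expected and becomes the E-trisubstituted alkene of the target.

Step 24
Reactants: 33 triene lactone: lactone 25 carrying at its α-carbon an (E)-configured (2E)-8-methyl-4-methylidenenona-2,7-dien-1-ylidene group
Product: 34 (1R,2S,5S,6R,10S)-7-[(E)-1,1-dimethoxypropan-2-ylidene]-2-[(2E,4E)-1-hydroxy-10-methyl-6-methylideneundeca-2,4,9-trien-2-yl]-6-(3-hydroxypropyl)-10-methylspiro[4.5]decane-1,10-diol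
Conditions: i-Bu2AlH, CH2Cl2, −78 → 0 °C; then aq. KNaC4H4O6
Reagents that add atoms: none
Why: The aluminium hydride reduces the unsaturated lactone in the 1,2 sense to the allylic alcohol and the C1 carbinol and cleaves the pivalate in the same operation; the acetal is inert to hydride at this temperature.

Step 25
Reactants: 34 (1R,2S,5S,6R,10S)-7-[(E)-1,1-dimethoxypropan-2-ylidene]-2-[(2E,4E)-1-hydroxy-10-methyl-6-methylideneundeca-2,4,9-trien-2-yl]-6-(3-hydroxypropyl)-10-methylspiro[4.5]decane-1,10-diol
Product: 35 (2E)-2-[(1R,2S,5S,6R,10S)-1,10-dihydroxy-2-[(2E,4E)-1-hydroxy-10-methyl-6-methylideneundeca-2,4,9-trien-2-yl]-6-(3-hydroxypropyl)-10-methylspiro[4.5]decan-7-ylidene]propanal (CNP0246965.4)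
Conditions: PPTS (cat.), acetone/H2O, rt
Reagents that add atoms: water, O
Why: Mild acid-catalysed hydrolysis of the α,β-unsaturated dimethyl acetal frees the enal; pyridinium tosylate in wet acetone should be too weak to ionise the allylic or tertiary alcohols or to protonate the triene.

## Compound list

1 | 2-allylcyclohexane-1,3-dione | C=CCC1C(=O)CCCC1=O | starting material
2 | 2-allyl-3-(2-methylpropoxy)cyclohex-2-en-1-one | C=CCC1=C(OCC(C)C)CCCC1=O | intermediate
3 | rac-2-allyl-6-methyl-3-(2-methylpropoxy)cyclohex-2-en-1-one | C=CCC1=C(OCC(C)C)CCC(C)C1=O | intermediate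
4 | 6-allyl-2-methyl-5-(2-methylpropoxy)cyclohexa-1,5-dien-1-yl trifluoromethanesulfonate | CC1=C(OS(=O)(=O)C(F)(F)F)C(CC=C)=C(OCC(C)C)CC1 | intermediate
5 | [6-allyl-2-methyl-5-(2-methylpropoxy)cyclohexa-1,5-dien-1-yl]trimethylstannane | CC1=C([Sn](C)(C)C)C(CC=C)=C(OCC(C)C)CC1 | intermediate
6 | cyclobutanone | O=C1CCC1 | starting material
7 | [6-allyl-2-methyl-5-(2-methylpropoxy)cyclohexa-1,5-dien-1-yl]lithium | CC1=C([Li])C(CC=C)=C(OCC(C)C)CC1 | intermediate
8 | lithium 1-[6-allyl-2-methyl-5-(2-methylpropoxy)cyclohexa-1,5-dien-1-yl]cyclobutan-1-olate | CC1=C(C2(O[Li])CCC2)C(CC=C)=C(OCC(C)C)CC1 | intermediate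
9 | {1-[6-allyl-2-methyl-5-(2-methylpropoxy)cyclohexa-1,5-dien-1-yl]cyclobutoxy}triethylsilane | CC1=C(C2(O[Si](CC)(CC)CC)CCC2)C(CC=C)=C(OCC(C)C)CC1 | intermediate
10 | rac-2-allyl-4-methyl-3-[1-(triethylsilyloxy)cyclobutyl]cyclohex-3-en-1-one | CC1=C(C2(O[Si](CC)(CC)CC)CCC2)C(CC=C)C(=O)CC1 | intermediate
11 | rac-(1R,2S)-2-allyl-4-methyl-3-[1-(triethylsilyloxy)cyclobutyl]cyclohex-3-en-1-ol (racemate, allyl and hydroxyl cis; one enantiomer drawn) | C=CC[C@@H]1[C@H](O)CCC(C)=C1C2(O[Si](CC)(CC)CC)CCC2 | intermediate
12 | (1R,2S)-2-allyl-4-methyl-3-[1-(triethylsilyloxy)cyclobutyl]cyclohex-3-en-1-yl acetate | C=CC[C@@H]1[C@H](OC(C)=O)CCC(C)=C1C2(O[Si](CC)(CC)CC)CCC2 | intermediate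
13 | (1R,2S)-2-[3-(9-borabicyclo[3.3.1]nonan-9-yl)propyl]-4-methyl-3-[1-(triethylsilyloxy)cyclobutyl]cyclohex-3-en-1-yl acetate | C(CC[C@@H]1[C@H](OC(C)=O)CCC(C)=C1C2(O[Si](CC)(CC)CC)CCC2)B3C4CCCC3CCC4 | intermediate
14 | (1R,2S)-2-(3-hydroxypropyl)-4-methyl-3-[1-(triethylsilyloxy)cyclobutyl]cyclohex-3-en-1-ol | OCCC[C@@H]1[C@H](O)CCC(C)=C1C2(O[Si](CC)(CC)CC)CCC2 | intermediate
15 | (1R,2S)-4-methyl-2-[3-(pivaloyloxy)propyl]-3-[1-(triethylsilyloxy)cyclobutyl]cyclohex-3-en-1-ol | CC(C)(C)C(=O)OCCC[C@@H]1[C@H](O)CCC(C)=C1C2(O[Si](CC)(CC)CC)CCC2 | intermediate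
16 | (1R,2R,3R,6S)-6-methyl-2-[3-(pivaloyloxy)propyl]-1-[1-(triethylsilyloxy)cyclobutyl]-7-oxabicyclo[4.1.0]heptan-3-ol (epoxide oxygen, hydroxyl and side chain all on one face) | CC[Si](CC)(CC)OC3(CCC3)[C@]12O[C@@]1(C)CC[C@@H](O)[C@H]2CCCOC(=O)C(C)(C)C | intermediate
17 | (1R,2R,3R,6S)-6-methyl-2-[3-(pivaloyloxy)propyl]-3-(triethylsilyloxy)-1-[1-(triethylsilyloxy)cyclobutyl]-7-oxabicyclo[4.1.0]heptane | CC[Si](CC)(CC)OC3(CCC3)[C@]12O[C@@]1(C)CC[C@@H](O[Si](CC)(CC)CC)[C@H]2CCCOC(=O)C(C)(C)C | intermediate
18 | (5R,6S,7R,10S)-10-hydroxy-10-methyl-6-[3-(pivaloyloxy)propyl]-7-(triethylsilyloxy)spiro[4.5]decan-1-one | C1CC[C@]2([C@H](CCCOC(=O)C(C)(C)C)[C@H](O[Si](CC)(CC)CC)CC[C@]2(C)O)C1=O | intermediate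
19 | methyl 2-[(2S,5R,6S,7R,10S)-10-hydroxy-10-methyl-1-oxo-6-[3-(pivaloyloxy)propyl]-7-(triethylsilyloxy)spiro[4.5]decan-2-yl]acetate | COC(=O)C[C@@H]1CC[C@]2([C@H](CCCOC(=O)C(C)(C)C)[C@H](O[Si](CC)(CC)CC)CC[C@]2(C)O)C1=O | intermediate
20 | methyl 2-[(1R,2S,5S,6S,7R,10S)-1,10-dihydroxy-10-methyl-6-[3-(pivaloyloxy)propyl]-7-(triethylsilyloxy)spiro[4.5]decan-2-yl]acetate | COC(=O)C[C@@H]1CC[C@]2([C@H](CCCOC(=O)C(C)(C)C)[C@H](O[Si](CC)(CC)CC)CC[C@]2(C)O)[C@@H]1O | intermediate
21 | cis-fused γ-lactone (C1–O to the C2 acetic acid arm) of (1R,2S,5S,6S,7R,10S)-7,10-dihydroxy-10-methyl-6-[3-(pivaloyloxy)propyl]spiro[4.5]decane | O=C1C[C@@H]2CC[C@]3([C@H](CCCOC(=O)C(C)(C)C)[C@H](O)CC[C@]3(C)O)[C@@H]2O1 | intermediate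
22 | the same lactone with a C7 ketone, (1R,2S,5S,6S,10S) | O=C1C[C@@H]2CC[C@]3([C@H](CCCOC(=O)C(C)(C)C)C(=O)CC[C@]3(C)O)[C@@H]2O1 | intermediate
23 | the same lactone with 7-hydroxy and 7-(prop-1-en-2-yl), (1R,2S,5S,6S,10S), both C7 epimers | O=C1C[C@@H]2CC[C@]3([C@H](CCCOC(=O)C(C)(C)C)C(O)(C(C)=C)CC[C@]3(C)O)[C@@H]2O1 | intermediate
24 | the same lactone with 7-[(E)-1-oxopropan-2-ylidene] (formyl cis to C8), (1R,2S,5S,6R,10S) | O=C1C[C@@H]2CC[C@]3([C@H](CCCOC(=O)C(C)(C)C)/C(=C(\C)C=O)CC[C@]3(C)O)[C@@H]2O1 | intermediate
25 | dimethyl acetal of 24, 7-[(E)-1,1-dimethoxypropan-2-ylidene] | O=C1C[C@@H]2CC[C@]3([C@H](CCCOC(=O)C(C)(C)C)/C(=C(\C)C(OC)OC)CC[C@]3(C)O)[C@@H]2O1 | intermediate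
26 | 6-methylhept-5-en-2-one | CC(=O)CCC=C(C)C | starting material
27 | 6-methylhepta-1,5-dien-2-yl trifluoromethanesulfonate | C=C(OS(=O)(=O)C(F)(F)F)CCC=C(C)C | intermediate
28 | 2-[(1E)-3,3-diethoxyprop-1-en-1-yl]-4,4,5,5-tetramethyl-1,3,2-dioxaborolane | CCOC(OCC)/C=C/B1OC(C)(C)C(C)(C)O1 | starting material
29 | (2E)-1,1-diethoxy-8-methyl-4-methylidenenona-2,7-diene | CCOC(OCC)/C=C/C(=C)CCC=C(C)C | intermediate
30 | (2E)-8-methyl-4-methylidenenona-2,7-dienal | O=C/C=C/C(=C)CCC=C(C)C | intermediate
31 | aldol adduct of 25 and 30 (α-[(2E)-1-hydroxy-8-methyl-4-methylidenenona-2,7-dien-1-yl] lactone, mixture at the two new centres) | C=C(CCC=C(C)C)/C=C/C(O)C1C(=O)O[C@@H]2[C@H]1CC[C@]23[C@H](CCCOC(=O)C(C)(C)C)/C(=C(\C)C(OC)OC)CC[C@]3(C)O | intermediate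
32 | methanesulfonate of 31 | C=C(CCC=C(C)C)/C=C/C(OS(C)(=O)=O)C1C(=O)O[C@@H]2[C@H]1CC[C@]23[C@H](CCCOC(=O)C(C)(C)C)/C(=C(\C)C(OC)OC)CC[C@]3(C)O | intermediate
33 | triene lactone, α-[(E)-alkylidene] with an (E)-diene, (1R,2S,5S,6R,10S) | C=C(CCC=C(C)C)/C=C/C=C1/C(=O)O[C@@H]2[C@H]1CC[C@]23[C@H](CCCOC(=O)C(C)(C)C)/C(=C(\C)C(OC)OC)CC[C@]3(C)O | intermediate
34 | (1R,2S,5S,6R,10S)-7-[(E)-1,1-dimethoxypropan-2-ylidene]-2-[(2E,4E)-1-hydroxy-10-methyl-6-methylideneundeca-2,4,9-trien-2-yl]-6-(3-hydroxypropyl)-10-methylspiro[4.5]decane-1,10-diol | C=C(/C=C/C=C(/CO)[C@@H]1CC[C@]2([C@H](CCCO)/C(=C(\C)C(OC)OC)CC[C@]2(C)O)[C@@H]1O)CCC=C(C)C | intermediate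
35 | (2E)-2-[(1R,2S,5S,6R,10S)-1,10-dihydroxy-2-[(2E,4E)-1-hydroxy-10-methyl-6-methylideneundeca-2,4,9-trien-2-yl]-6-(3-hydroxypropyl)-10-methylspiro[4.5]decan-7-ylidene]propanal (CNP0246965.4) | C=C(/C=C/C=C(/CO)[C@@H]1CC[C@]2([C@H](CCCO)/C(=C(\C)C=O)CC[C@]2(C)O)[C@@H]1O)CCC=C(C)C | target

## Step count and least certain steps

Total step count: 25. Longest linear sequence: 23 steps (steps 1–19 and 22–25); the dienal branch (steps 20–21) joins in step 22.

**Step 13 (key step).** The most likely failure is cleavage of the C10–O bond in place of the C5–O bond (ionisation at the methyl-bearing carbon, followed by hydride or methyl shift or elimination). A second risk is loss of a silyl group before migration, which would let the free C7 hydroxyl bind the Lewis acid. Both carbons of the epoxide are tertiary, so the bias rests on the assistance of the strained migrating bond.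
Fallback, from 17 back to 18: Bu4NF removes both silyl ethers and gives the free epoxy cyclobutanol (1S,2R,3R,6S)-1-(1-hydroxycyclobutyl)-6-methyl-2-[3-(pivaloyloxy)propyl]-7-oxabicyclo[4.1.0]heptan-3-ol F1. Excess Et2AlCl in CH2Cl2 at −78 °C turns the cyclobutanol into an aluminium alkoxide that chelates the epoxide oxygen, so that the shift is pushed by the alkoxide and not only pulled by an external acid; this gives the keto diol (5R,6S,7R,10S)-7,10-dihydroxy-10-methyl-6-[3-(pivaloyloxy)propyl]spiro[4.5]decan-1-one F2. Selective silylation of the secondary hydroxyl (Et3SiCl, imidazole) returns to 18.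

**Step 11 (directed epoxidation).** Oxygen delivery may be slow or go to the wrong face. The directing hydroxyl must become axial, which pushes the cis side chain into the pseudo-equatorial position against the bulky substituent on the alkene; the epoxide could also rearrange early on the Lewis-acidic metal.
Fallback, from 15 back to 16: face selection is handed from the substrate to the catalyst. Zr(Ot-Bu)4 or Hf(Ot-Bu)4 with a C2-symmetric chiral bishydroxamic acid ligand and cumene hydroperoxide, a system made for homoallylic alcohols, is used with the ligand enantiomer that matches the 1R carbinol. No new compound is formed.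

**Step 8 (resolution).** Acyl transfer may be slow or poorly selective on a hindered cis-2-substituted cyclohexenol flanked by the bulky alkene substituent, so that the resolution stays incomplete.
Fallback, from racemic 11 back to 14: esterification with (2S)-2-methoxy-2-phenylacetic acid (DCC, DMAP, CH2Cl2) gives two diastereomers separable on silica, (1R,2S)-2-allyl-4-methyl-3-[1-(triethylsilyloxy)cyclobutyl]cyclohex-3-en-1-yl (2S)-2-methoxy-2-phenylacetate F3 and its (1S,2R)-cyclohexenyl diastereomer F4. F3 is taken through the conditions of step 9, in which its 9-BBN adduct F5 is oxidised and the ester saponified, and rejoins the route at 14.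

**Step 14 (C2 alkylation).** Retro-aldol opening of ring B may occur before the enolate is formed or after the alkylated ketone is regenerated. The electrophile may also enter the wrong face of C2, which would give a hydroxy ester in step 15 that cannot lactonise.
Fallback, from 18 back to 22: C2 is set from the C1 oxygen by an Ueno–Stork sequence.
- IBX (DMSO, 70 °C) dehydrogenates 18 to the spiro enone (5R,6S,7R,10S)-10-hydroxy-10-methyl-6-[3-(pivaloyloxy)propyl]-7-(triethylsilyloxy)spiro[4.5]dec-2-en-1-one F6.
- Me4NBH(OAc)3 gives the allylic alcohol (1R,5S,6S,7R,10S)-10-methyl-6-[3-(pivaloyloxy)propyl]-7-(triethylsilyloxy)spiro[4.5]dec-2-ene-1,10-diol F7 by hydroxyl-directed 1,2-reduction.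
- N-bromosuccinimide and ethyl vinyl ether give the 1-O-(2-bromo-1-ethoxyethyl) acetal F8.
- Bu3SnH with AIBN closes the cis-fused bicyclic ethyl acetal F9 by 5-exo radical cyclisation.
- CrO3/H2SO4 in acetone oxidises the acetal to the lactone, removes the silyl ether and oxidises C7, which returns to the route at 22.

**Step 18 (Babler–Dauben transposition).** The sigmatropic shift has no built-in E/Z control. The acidic chromium reagent may also cause loss of water from the tertiary allylic alcohol, or attack of the C10 hydroxyl on a C7 cation.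
Fallback, from 23 back to 24: catalytic Ph3SiOReO3 isomerises 23 under neutral conditions to the primary allylic alcohol F10, the lactone with a 7-[(E)-1-hydroxypropan-2-ylidene] group. Its geometrical isomers do not interconvert and can be separated; MnO2 then oxidises the E isomer to 24.

## Further compounds

F1 | step 13 | (1S,2R,3R,6S)-1-(1-hydroxycyclobutyl)-6-methyl-2-[3-(pivaloyloxy)propyl]-7-oxabicyclo[4.1.0]heptan-3-ol | OC3(CCC3)[C@]12O[C@@]1(C)CC[C@@H](O)[C@H]2CCCOC(=O)C(C)(C)C
F2 | step 13 | (5R,6S,7R,10S)-7,10-dihydroxy-10-methyl-6-[3-(pivaloyloxy)propyl]spiro[4.5]decan-1-one | C1CC[C@]2([C@H](CCCOC(=O)C(C)(C)C)[C@H](O)CC[C@]2(C)O)C1=O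
F0 | step 11 | none | none
F3 | step 8 | (1R,2S)-2-allyl-4-methyl-3-[1-(triethylsilyloxy)cyclobutyl]cyclohex-3-en-1-yl (2S)-2-methoxy-2-phenylacetate | C=CC[C@@H]1[C@H](OC(=O)[C@@H](OC)c3ccccc3)CCC(C)=C1C2(O[Si](CC)(CC)CC)CCC2
F4 | step 8 | (1S,2R)-2-allyl-4-methyl-3-[1-(triethylsilyloxy)cyclobutyl]cyclohex-3-en-1-yl (2S)-2-methoxy-2-phenylacetate | C=CC[C@H]1[C@@H](OC(=O)[C@@H](OC)c3ccccc3)CCC(C)=C1C2(O[Si](CC)(CC)CC)CCC2
F5 | step 8 | 9-BBN adduct of F3 at the terminal carbon of the allyl group | C(CC[C@@H]1[C@H](OC(=O)[C@@H](OC)c3ccccc3)CCC(C)=C1C2(O[Si](CC)(CC)CC)CCC2)B4C5CCCC4CCC5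
F6 | step 14 | (5R,6S,7R,10S)-10-hydroxy-10-methyl-6-[3-(pivaloyloxy)propyl]-7-(triethylsilyloxy)spiro[4.5]dec-2-en-1-one | C1=CC[C@]2([C@H](CCCOC(=O)C(C)(C)C)[C@H](O[Si](CC)(CC)CC)CC[C@]2(C)O)C1=O
F7 | step 14 | (1R,5S,6S,7R,10S)-10-methyl-6-[3-(pivaloyloxy)propyl]-7-(triethylsilyloxy)spiro[4.5]dec-2-ene-1,10-diol | C1=CC[C@]2([C@H](CCCOC(=O)C(C)(C)C)[C@H](O[Si](CC)(CC)CC)CC[C@]2(C)O)[C@@H]1O
F8 | step 14 | 1-O-(2-bromo-1-ethoxyethyl) acetal of F7 (acetal carbon as a mixture) | C1=CC[C@]2([C@H](CCCOC(=O)C(C)(C)C)[C@H](O[Si](CC)(CC)CC)CC[C@]2(C)O)[C@@H]1OC(CBr)OCC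
F9 | step 14 | cis-fused bicyclic ethyl acetal (C1–O–CH(OEt)–CH2–C2) of the (1R,2S,5S,6S,7R,10S) spirodecane, 7-triethylsilyl ether | CCOC1C[C@@H]2CC[C@]3([C@H](CCCOC(=O)C(C)(C)C)[C@H](O[Si](CC)(CC)CC)CC[C@]3(C)O)[C@@H]2O1
F10 | step 18 | lactone of 24 with 7-[(E)-1-hydroxypropan-2-ylidene] in place of the enal | O=C1C[C@@H]2CC[C@]3([C@H](CCCOC(=O)C(C)(C)C)/C(=C(\C)CO)CC[C@]3(C)O)[C@@H]2O1
A1 | alternative 1 | spiro[4.5]deca-2,8-diene-1,7-dione with the C6 3-(tert-butyldimethylsilyloxy)propyl chain and C10 methyl and methoxymethoxy groups | O=C1C=CC[C@]12[C@H](CCCO[Si](C)(C)C(C)(C)C)C(=O)C=C[C@]2(C)OCOC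
A2 | alternative 2 | cyclobutane-fused 2,2-dimethyl-1,3-dioxan-4-one photoadduct containing ring B, with C1 tert-butyldimethylsilyl ether and C10 methoxymethyl ether | C1CC[C@]2([C@@H]3C[C@H]4C(=O)OC(C)(C)O[C@@]34CC[C@]2(C)OCOC)[C@@H]1O[Si](C)(C)C(C)(C)C
A3 | alternative 3 | spiro cyclopentanol with cis C2 alkenyl arm (CH2O-p-methoxybenzyl and CH2O-silyl termini), C7 dioxolane ketal and C10 triethylsilyl ether | CC(C)(C)[Si](C)(C)OC/C=C(/COCc3ccc(OC)cc3)[C@@H]1CC[C@]2([C@H](CCCO[Si](C)(C)C(C)(C)C)C4(OCCO4)CC[C@]2(C)O[Si](CC)(CC)CC)[C@@H]1O
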